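**Plan**
- Retrosynthetic cuts, in order: the C6–O acyl bond and two silyl ethers; the C7–OH/Δ8 allylic system back to C9–OH/Δ7 (1,3-transposition) and then the C9–C11 bond; the C6 oxygen; the C3–C4 bond of ring A; the C10–C1 and C10–CH3 bonds.
- Forward: ring B is (R)-carvone; its α'-carbon (future C10) is methylated and then 3-halopropylated; ring A is closed between C3 and C4; C6 is oxidized and reduced; the side chain is added to the C9 ketone; acid moves the oxygen from C9 to C7; O6 is acylated.
- Enabling feature: C4 is a gem-dimethyl quaternary carbon bonded to C5, that is, the Markovnikov carbon of the isopropenyl group carvone already carries on C5. C3 is a plain CH2 three bonds from C10, the α'-carbon of the carvone ketone (C9). A tertiary radical at C4 can therefore be joined to a primary C3–I and ring A closes without any residual functional group.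
- Stereochemistry: C5 from (R)-carvone; C10 by alkylation anti to the isopropenyl group (hence trans fusion); C6 by α-face hydride delivery (β face blocked by the C10 and C4β methyls); C7 by axial α-face capture of the allyl cation anti to the axial 6β-OH; 13E by syn-carboalumination.

Key step: step 4

Remark: bicyclic compounds are numbered as labdanes (ring A C1–C5 and C10, ring B C5–C10, side chain C11–C16, C17 on C8, C18/C19 on C4, C20 on C10), β is the face of the C10 methyl, and monocyclic compounds carry carvone numbering. (R)-(−)-Carvone and tert-butyl(but-3-yn-1-yloxy)dimethylsilane are taken as commercial.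

Step 1
Reactants: 1 (R)-(−)-carvone
Product: 3 (5R)-2,6-dimethyl-5-(prop-1-en-2-yl)cyclohex-2-en-1-one (6-methylcarvone; both C6 epimers), via lithium dienolate of carvone 2 (not isolated)
Conditions: LiN(i-Pr)2, THF, −78 °C; MeI, −78 → 0 °C
Reagents that add atoms: iodomethane CI
Why: Kinetic α'-deprotonation gives the cross-conjugated dienolate, whose C-methylation (enolate alkylation) installs the future C20; the new centre forms as an epimer mixture, which does not matter because it is planarized again in step 2.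

Step 2
Reactants: 3 6-methylcarvone
Product: 5 (5S,6S)-6-(3-chloropropyl)-2,6-dimethyl-5-(prop-1-en-2-yl)cyclohex-2-en-1-one, via lithium enolate of 6-methylcarvone 4 (not isolated)
Conditions: LiN(i-Pr)2, THF, −78 → −20 °C; DMPU, ICH2CH2CH2Cl, −78 °C → rt
Reagents that add atoms: 1-chloro-3-iodopropane ClCCCI
Why: The fully substituted enolate is alkylated at the iodide terminus (SN2 enolate alkylation, chloride untouched) on the face anti to the neighbouring isopropenyl group, which sets the quaternary future C10 with the methyl cis and the three-carbon arm trans to the isopropenyl group.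

Step 3
Reactants: 5 chloropropyl enone
Product: 6 (5S,6S)-6-(3-iodopropyl)-2,6-dimethyl-5-(prop-1-en-2-yl)cyclohex-2-en-1-one
Conditions: NaI, acetone, reflux
Reagents that add atoms: sodium iodide [Na+].[I-]
Why: Finkelstein halide exchange, driven by precipitation of NaCl, gives the primary iodide needed for nickel activation; no stereocentre is touched.

Step 4
Reactants: 6 iodopropyl enone
Product: 7 (4aS,8aS)-2,5,5,8a-tetramethyl-4a,5,6,7,8,8a-hexahydronaphthalen-1(4H)-one (trans-fused; labdane 7-en-9-one)
Conditions: Fe(acac)3 (20 mol %), Ni(acac)2 (5 mol %), Ph(i-PrO)SiH2, K2CO3, ClCH2CH2Cl, 25 °C, high dilution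
Reagents that add atoms: none
Why: Proposed new method: the iron hydride formed from Fe(acac)3 and the silane transfers a hydrogen atom to the CH2 terminus of the electron-rich isopropenyl group (Markovnikov MHAT) and leaves a tertiary radical at the future C4, while low-valent nickel activates the primary C3–I bond; capture of the radical by the alkylnickel gives a seven-membered dialkylnickel metallacycle in the trivalent state, whose C(sp3)–C(sp3) reductive elimination forms the C3–C4 bond and the gem-dimethyl quaternary carbon. The closest known reaction type is the intermolecular metal-hydride/nickel dual-catalytic Markovnikov hydroalkylation of 1,1-disubstituted alkenes with primary alkyl iodides that builds quaternary carbons; only the intramolecular, ring-forming use is new. Ring A closes as a six-membered ring by a formal 6-exo-tet alkylation of the C4 radical (reductive elimination from the nickelacycle), not by addition to a π bond. No new stereocentre forms because C4 carries two methyls; the trans fusion follows from C5 (carvone) and C10 (step 2), whose isopropenyl and iodopropyl arms are trans-diequatorial and close without strain. The step needs H-atom transfer to the isopropenyl group in the presence of the enone, and coupling faster than reduction or 7-endo cyclization of the iodide: the nucleophilic hydride prefers the electron-rich 1,1-disubstituted alkene over the electron-poor enone, the tertiary radical cannot reach the enone in a favourable ring size, and high dilution with the two termini held gauche on the ring favours intramolecular coupling.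

Step 5
Reactants: 7 bicyclic enone
Product: 9 (4aS,8aS)-2,5,5,8a-tetramethyl-4a,5,6,7,8,8a-hexahydronaphthalene-1,4-dione (labdane 7-ene-6,9-dione), via 6-tert-butylperoxy enone 8 (not isolated)
Conditions: Pd(OH)2/C (cat.), t-BuOOH, K2CO3 (cat.), CH2Cl2, 4 °C
Reagents that add atoms: tert-butyl hydroperoxide CC(C)(C)OO
Why: The γ-methylene (C6) of the enone is oxidized by the palladium/hydroperoxide γ-peroxidation–elimination that converts enones into 1,4-enediones, the peroxy ether collapsing to the carbonyl under the basic conditions; C5 is expected to stay trans because that is the more stable fusion.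

Step 6
Reactants: 9 enedione
Product: 10 (4R,4aS,8aS)-4-hydroxy-2,5,5,8a-tetramethyl-4a,5,6,7,8,8a-hexahydronaphthalen-1(4H)-one (6β-hydroxy-7-en-9-one)
Conditions: NaBH4, CeCl3·7H2O, MeOH, −78 °C
Reagents that add atoms: none
Why: Luche 1,2-reduction should take the C6 carbonyl, whose α-face neighbour is only the C5 hydrogen, rather than the C9 carbonyl flanked by quaternary C10 and the C8 methyl (as in 2,6,6-trimethylcyclohex-2-ene-1,4-dione, where the carbonyl remote from the quaternary carbon reacts); hydride must come from the α face because the β face of C6 is covered by the syn-axial C10 and C4β methyls, giving the axial 6β-alcohol.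

Step 7
Reactants: 11 tert-butyl(but-3-yn-1-yloxy)dimethylsilane
Product: 14 (E)-5-[(tert-butyldimethylsilyl)oxy]-3-methylpent-2-en-1-ol, via alkenyldimethylalane 12 (not isolated), via lithium alkenylaluminate 13 (not isolated)
Conditions: Me3Al, Cp2ZrCl2 (cat.), CH2Cl2, 0 °C → rt; n-BuLi, THF, −78 °C; (CH2O)n, −78 °C → rt; aqueous work-up
Reagents that add atoms: trimethylaluminium C[Al](C)C; formaldehyde (as paraformaldehyde) C=O
Why: Zirconium-catalysed syn-carboalumination of the terminal alkyne (Negishi carboalumination) places CH3 and Al cis, which fixes the E trisubstituted alkene, and the ate complex is hydroxymethylated with retention at the alkenyl carbon.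

Step 8
Reactants: 14 allylic alcohol
Product: 15 (E)-1-[(tert-butyldiphenylsilyl)oxy]-5-[(tert-butyldimethylsilyl)oxy]-3-methylpent-2-ene
Conditions: t-BuPh2SiCl, imidazole, DMF, rt
Reagents that add atoms: tert-butyl(chloro)diphenylsilane CC(C)(C)[Si](Cl)(c1ccccc1)c1ccccc1
Why: Standard silylation of the primary allylic alcohol gives an acid-robust silyl ether that should survive steps 9, 11 and 12.

Step 9
Reactants: 15 bis-silyl ether
Product: 16 (E)-5-[(tert-butyldiphenylsilyl)oxy]-3-methylpent-3-en-1-ol
Conditions: camphorsulfonic acid (cat.), MeOH/CH2Cl2, 0 °C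
Reagents that add atoms: none
Why: Acid-catalysed methanolysis removes the primary tert-butyldimethylsilyl ether much faster than the bulkier tert-butyldiphenylsilyl ether (selective desilylation).

Step 10
Reactants: 16 homoallylic alcohol
Product: 17 (E)-tert-butyl[(5-iodo-3-methylpent-2-en-1-yl)oxy]diphenylsilane
Conditions: I2, PPh3, imidazole, CH2Cl2, 0 °C → rt
Reagents that add atoms: iodine II
Why: Appel-type iodination converts the primary alcohol into the primary iodide by SN2 without touching the alkene geometry.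

Step 11
Reactants: 10 6β-hydroxy enone; 17 side-chain iodide
Product: 20 (1S,4R,4aS,8aS)-1-[(E)-5-(tert-butyldiphenylsilyloxy)-3-methylpent-3-en-1-yl]-2,5,5,8a-tetramethyl-1,4,4a,5,6,7,8,8a-octahydronaphthalene-1,4-diol (labdane numbering: 6β-OH; C9 bears OH β/side chain α; Δ7), via side-chain organolithium 18 (not isolated), via bromomagnesium 6β-alkoxide 19 (not isolated)
Conditions: 17: t-BuLi (2 equiv), Et2O/pentane, −78 °C; 10: MeMgBr (1 equiv), THF, −78 °C; combine, −78 → −30 °C; H2O
Reagents that add atoms: none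
Why: Iodine–lithium exchange gives the primary organolithium, which adds 1,2 to the enone carbonyl (the 6-OH is masked as its magnesium alkoxide and C10 has no hydrogen to enolize) from the α face, anti to the axial C10 methyl, to give the tertiary allylic alcohol.

Step 12
Reactants: 20 ene-1,4-diol
Product: 21 (13E)-15-[(tert-butyldiphenylsilyl)oxy]labda-8,13-diene-6β,7α-diol
Conditions: TsOH·H2O (cat.), THF/H2O, 0 °C → rt
Reagents that add atoms: water O
Why: Acid-catalysed 1,3-transposition of the tertiary allylic alcohol through the C9–C8–C7 allyl cation is driven towards the secondary alcohol with the tetrasubstituted Δ8 alkene; water should enter at C7 from the axial α face, anti to the axial 6β-hydroxyl, which can assist through a transient β-epoxide (trans-diaxial opening, Fürst–Plattner), while loss of the equatorial C6–H is stereoelectronically disfavoured.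

Step 13
Reactants: 21 6β,7α-diol
Product: 22 (13E)-15-[(tert-butyldiphenylsilyl)oxy]-7α-[(triethylsilyl)oxy]labda-8,13-dien-6β-ol
Conditions: Et3SiCl, imidazole, DMF, 0 °C
Reagents that add atoms: chlorotriethylsilane CC[Si](Cl)(CC)CC
Why: The allylic 7α-hydroxyl is silylated selectively because the 6β-hydroxyl is syn-diaxial to the C10 and C4β methyls (steric differentiation of a diol).

Step 14
Reactants: 22 7-O-silyl alcohol
Product: 23 (13E)-15-[(tert-butyldiphenylsilyl)oxy]-7α-[(triethylsilyl)oxy]labda-8,13-dien-6β-yl 3-methylbutanoate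
Conditions: (i-BuCO)2O, 4-dimethylaminopyridine (cat.), Et3N, toluene, 60 °C
Reagents that add atoms: 3-methylbutanoic anhydride CC(C)CC(=O)OC(=O)CC(C)C
Why: With every other hydroxyl masked, nucleophile-catalysed acylation at elevated temperature esterifies the hindered axial 6β-hydroxyl, and the trans-diaxial relation to O7 excludes silyl migration.

Step 15
Reactants: 23 protected ester
Product: 24 6β-(3-methylbutanoyloxy)labda-8,13E-diene-7α,15-diol (CNP0173680.1)
Conditions: Bu4NF, AcOH, THF, 0 °C → rt
Reagents that add atoms: none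
Why: Buffered fluoride cleaves both silyl ethers (Si–F bond formation) without ester cleavage, and acyl migration to O7 is geometrically impossible for the trans-diaxial pair.

**Compound list**
1 | (R)-(−)-carvone, (5R)-2-methyl-5-(prop-1-en-2-yl)cyclohex-2-en-1-one | O=C1C[C@H](C(C)=C)CC=C1C | starting material
2 | lithium cross-conjugated dienolate of 1 (O–Li on C1, C1=C6) | [Li]OC1=C[C@H](C(C)=C)CC=C1C | intermediate
3 | (5R)-2,6-dimethyl-5-(prop-1-en-2-yl)cyclohex-2-en-1-one (C6 epimers) | O=C1C(C)[C@H](C(C)=C)CC=C1C | intermediate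
4 | lithium enolate of 3 (O–Li on C1, C1=C6 tetrasubstituted) | [Li]OC1=C(C)[C@H](C(C)=C)CC=C1C | intermediate
5 | (5S,6S)-6-(3-chloropropyl)-2,6-dimethyl-5-(prop-1-en-2-yl)cyclohex-2-en-1-one | O=C1[C@@](C)(CCCCl)[C@H](C(C)=C)CC=C1C | intermediate
6 | (5S,6S)-6-(3-iodopropyl)-2,6-dimethyl-5-(prop-1-en-2-yl)cyclohex-2-en-1-one | O=C1[C@@](C)(CCCI)[C@H](C(C)=C)CC=C1C | intermediate
7 | (4aS,8aS)-2,5,5,8a-tetramethyl-4a,5,6,7,8,8a-hexahydronaphthalen-1(4H)-one | O=C1[C@@]2(C)CCCC(C)(C)[C@@H]2CC=C1C | intermediate
8 | (4aS,8aS)-4-(tert-butylperoxy)-2,5,5,8a-tetramethyl-4a,5,6,7,8,8a-hexahydronaphthalen-1(4H)-one (C4 epimers) | O=C1[C@@]2(C)CCCC(C)(C)[C@@H]2C(OOC(C)(C)C)C=C1C | intermediate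
9 | (4aS,8aS)-2,5,5,8a-tetramethyl-4a,5,6,7,8,8a-hexahydronaphthalene-1,4-dione | O=C1[C@@]2(C)CCCC(C)(C)[C@@H]2C(=O)C=C1C | intermediate
10 | (4R,4aS,8aS)-4-hydroxy-2,5,5,8a-tetramethyl-4a,5,6,7,8,8a-hexahydronaphthalen-1(4H)-one | O=C1[C@@]2(C)CCCC(C)(C)[C@@H]2[C@H](O)C=C1C | intermediate
11 | tert-butyl(but-3-yn-1-yloxy)dimethylsilane | C#CCCO[Si](C)(C)C(C)(C)C | starting material
12 | (E)-[4-(tert-butyldimethylsilyloxy)-2-methylbut-1-en-1-yl]dimethylalane | C[Al](C)/C=C(C)/CCO[Si](C)(C)C(C)(C)C | intermediate
13 | lithium butyl[(E)-4-(tert-butyldimethylsilyloxy)-2-methylbut-1-en-1-yl]dimethylaluminate | [Li+].CCCC[Al-](C)(C)/C=C(C)/CCO[Si](C)(C)C(C)(C)C | intermediate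
14 | (E)-5-[(tert-butyldimethylsilyl)oxy]-3-methylpent-2-en-1-ol | OC/C=C(C)/CCO[Si](C)(C)C(C)(C)C | intermediate
15 | (E)-1-[(tert-butyldiphenylsilyl)oxy]-5-[(tert-butyldimethylsilyl)oxy]-3-methylpent-2-ene | CC(C)(C)[Si](C)(C)OCC/C(C)=C/CO[Si](c1ccccc1)(c1ccccc1)C(C)(C)C | intermediate
16 | (E)-5-[(tert-butyldiphenylsilyl)oxy]-3-methylpent-3-en-1-ol | OCC/C(C)=C/CO[Si](c1ccccc1)(c1ccccc1)C(C)(C)C | intermediate
17 | (E)-tert-butyl[(5-iodo-3-methylpent-2-en-1-yl)oxy]diphenylsilane | ICC/C(C)=C/CO[Si](c1ccccc1)(c1ccccc1)C(C)(C)C | intermediate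
18 | [(E)-5-(tert-butyldiphenylsilyloxy)-3-methylpent-3-en-1-yl]lithium | [Li]CC/C(C)=C/CO[Si](c1ccccc1)(c1ccccc1)C(C)(C)C | intermediate
19 | bromomagnesium 6β-alkoxide of 10 | O=C1[C@@]2(C)CCCC(C)(C)[C@@H]2[C@H](O[Mg]Br)C=C1C | intermediate
20 | (1S,4R,4aS,8aS)-1-[(E)-5-(tert-butyldiphenylsilyloxy)-3-methylpent-3-en-1-yl]-2,5,5,8a-tetramethyl-1,4,4a,5,6,7,8,8a-octahydronaphthalene-1,4-diol | O[C@]1(CC/C(C)=C/CO[Si](c3ccccc3)(c3ccccc3)C(C)(C)C)[C@@]2(C)CCCC(C)(C)[C@@H]2[C@H](O)C=C1C | intermediate
21 | (13E)-15-[(tert-butyldiphenylsilyl)oxy]labda-8,13-diene-6β,7α-diol | CC1=C(CC/C(C)=C/CO[Si](c3ccccc3)(c3ccccc3)C(C)(C)C)[C@@]2(C)CCCC(C)(C)[C@@H]2[C@H](O)[C@H]1O | intermediate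
22 | (13E)-15-[(tert-butyldiphenylsilyl)oxy]-7α-[(triethylsilyl)oxy]labda-8,13-dien-6β-ol | CC1=C(CC/C(C)=C/CO[Si](c3ccccc3)(c3ccccc3)C(C)(C)C)[C@@]2(C)CCCC(C)(C)[C@@H]2[C@H](O)[C@H]1O[Si](CC)(CC)CC | intermediate
23 | (13E)-15-[(tert-butyldiphenylsilyl)oxy]-7α-[(triethylsilyl)oxy]labda-8,13-dien-6β-yl 3-methylbutanoate | CC1=C(CC/C(C)=C/CO[Si](c3ccccc3)(c3ccccc3)C(C)(C)C)[C@@]2(C)CCCC(C)(C)[C@@H]2[C@H](OC(=O)CC(C)C)[C@H]1O[Si](CC)(CC)CC | intermediate
24 | 6β-(3-methylbutanoyloxy)labda-8,13E-diene-7α,15-diol | CC1=C(CC/C(C)=C/CO)[C@@]2(C)CCCC(C)(C)[C@@H]2[C@H](OC(=O)CC(C)C)[C@H]1O | target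

**Step count**
Total: 15 steps. Longest linear sequence: 11 steps (steps 1–6 and 11–15); the side-chain branch is steps 7–10.

**Steps most likely to fail**

1. Step 4 (proposed new method). What may go wrong: hydrogen-atom transfer to the enone, or nickel-mediated reduction or 7-endo radical cyclization of the primary iodide, may outrun the C–C coupling. The fallback uses known chemistry, sets out from 3 and comes back at 7. Enolate 4 is alkylated with methyl 2-(bromomethyl)acrylate (LiN(i-Pr)2, THF, −78 °C), again anti to the isopropenyl group, to give methyl 2-{[(1S,6S)-1,3-dimethyl-2-oxo-6-(prop-1-en-2-yl)cyclohex-3-en-1-yl]methyl}prop-2-enoate F1. Fe(acac)3/PhSiH3 in EtOH/(CH2OH)2 at 60 °C then effects the hydrogen-atom-transfer Giese cyclization, a 6-endo-trig attack of the C4 radical on the acrylate CH2 (C3), to the ring A keto ester methyl (4aS,8aS)-4,4,7,8a-tetramethyl-8-oxo-1,2,3,4,4a,5,8,8a-octahydronaphthalene-2-carboxylate F2. Saponification (LiOH, THF/H2O) gives the acid F3, and acridinium-photocatalysed hydrodecarboxylation (9-mesityl-10-methylacridinium tetrafluoroborate, PhSSPh, i-Pr2NEt, CF3CH2OH, blue light) returns 7.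

2. Step 12. What may go wrong: E1 loss of a proton from C11 or C17 to dienes, capture of the allyl cation by the side-chain alkene or by O6, or erosion of facial selectivity at C7. The fallback sets out from 20 and comes back at 21. Selective silylation of the secondary hydroxyl (Et3SiCl, imidazole, 4-dimethylaminopyridine, DMF) gives the 6-O-triethylsilyl ether of 20 F4. Babler–Dauben oxidative transposition (pyridinium chlorochromate (C5H5NH)[CrO3Cl], NaOAc, CH2Cl2) gives (13E)-15-[(tert-butyldiphenylsilyl)oxy]-6β-[(triethylsilyl)oxy]labda-8,13-dien-7-one F5. HF·pyridine (THF, 0 °C) frees (13E)-15-[(tert-butyldiphenylsilyl)oxy]-6β-hydroxylabda-8,13-dien-7-one F6 without touching the tert-butyldiphenylsilyl ether. Hydroxyl-directed reduction with Me4NBH(OAc)3 (AcOH/MeCN, −20 °C; Saksena–Evans reduction) then delivers hydride from the 6β-oxygen to the β face of C7 and should give the trans 6β,7α-diol 21.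

3. Step 6. What may go wrong: hydride attack at the C9 carbonyl in competition with C6, or over-reduction to the diol. The fallback sets out from 7 and comes back at 20, so the enedione is never made. Organolithium 18 is added directly to enone 7 (Et2O/THF, −78 °C) to give the tertiary allylic alcohol (C9 OH β, side chain α, Δ7) F7. Allylic oxidation of the ring CH2 at C6 (Rh2(cap)4 with cap = caprolactamate (cat.), t-BuOOH, K2CO3, CH2Cl2) gives the 9β-hydroxy-7-en-6-one F8, which holds a single carbonyl. Luche reduction (NaBH4, CeCl3·7H2O, MeOH, −78 °C) from the α face then returns 20.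

**Further compounds**
F1 | step 4 | methyl 2-{[(1S,6S)-1,3-dimethyl-2-oxo-6-(prop-1-en-2-yl)cyclohex-3-en-1-yl]methyl}prop-2-enoate | O=C1[C@@](C)(CC(=C)C(=O)OC)[C@H](C(C)=C)CC=C1C
F2 | step 4 | methyl (4aS,8aS)-4,4,7,8a-tetramethyl-8-oxo-1,2,3,4,4a,5,8,8a-octahydronaphthalene-2-carboxylate (C2 epimers) | O=C1[C@@]2(C)CC(C(=O)OC)CC(C)(C)[C@@H]2CC=C1C
F3 | step 4 | (4aS,8aS)-4,4,7,8a-tetramethyl-8-oxo-1,2,3,4,4a,5,8,8a-octahydronaphthalene-2-carboxylic acid (C2 epimers) | O=C1[C@@]2(C)CC(C(O)=O)CC(C)(C)[C@@H]2CC=C1C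
F4 | step 12 | 6-O-triethylsilyl ether of 20 | O[C@]1(CC/C(C)=C/CO[Si](c3ccccc3)(c3ccccc3)C(C)(C)C)[C@@]2(C)CCCC(C)(C)[C@@H]2[C@H](O[Si](CC)(CC)CC)C=C1C
F5 | step 12 | (13E)-15-[(tert-butyldiphenylsilyl)oxy]-6β-[(triethylsilyl)oxy]labda-8,13-dien-7-one | CC1=C(CC/C(C)=C/CO[Si](c3ccccc3)(c3ccccc3)C(C)(C)C)[C@@]2(C)CCCC(C)(C)[C@@H]2[C@H](O[Si](CC)(CC)CC)C1=O
F6 | step 12 | (13E)-15-[(tert-butyldiphenylsilyl)oxy]-6β-hydroxylabda-8,13-dien-7-one | CC1=C(CC/C(C)=C/CO[Si](c3ccccc3)(c3ccccc3)C(C)(C)C)[C@@]2(C)CCCC(C)(C)[C@@H]2[C@H](O)C1=O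
F7 | step 6 | (1S,4aS,8aS)-1-[(E)-5-(tert-butyldiphenylsilyloxy)-3-methylpent-3-en-1-yl]-2,5,5,8a-tetramethyl-1,4,4a,5,6,7,8,8a-octahydronaphthalen-1-ol | O[C@]1(CC/C(C)=C/CO[Si](c3ccccc3)(c3ccccc3)C(C)(C)C)[C@@]2(C)CCCC(C)(C)[C@@H]2CC=C1C
F8 | step 6 | 6-oxo derivative of F7 (9β-hydroxy-7-en-6-one) | O[C@]1(CC/C(C)=C/CO[Si](c3ccccc3)(c3ccccc3)C(C)(C)C)[C@@]2(C)CCCC(C)(C)[C@@H]2C(=O)C=C1C
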